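- The leftover I start from: by the last reading of Wednesday's run the solid electrophile has lost 32.5% of its charge, but product stands at 26.3%, so part of what left the solid is not yet product.

| flask | solid electrophile | nucleophile | remark | time |
|---|---|---|---|---|
| Wednesday's | 0.60 M | 0.40 M | run made earlier |  |
| Tuesday's | 0.80 M | 0.40 M | run made earlier |  |
| beta | 0.40 M | 1.60 M |  | 3.0 h |
| delta | 0.40 M | 0.800 M |  | 3.0 h |
| zeta | 0.40 M | 0.400 M |  | 3.0 h |

| run | time / min | solid electrophile / % | product / % |
|---|---|---|---|
| Wednesday's | 20.0 | 93.0 | 4.4 |
| Wednesday's | 40.0 | 91.4 | 8.7 |
| Wednesday's | 60.0 | 85.4 | 12.4 |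
| Wednesday's | 80.0 | 77.1 | 17.3 |
| Wednesday's | 120 | 67.5 | 26.3 |
| Tuesday's | 20.0 | 94.0 | 2.3 |
| Tuesday's | 40.0 | 92.1 | 7.2 |
| Tuesday's | 60.0 | 87.7 | 10.1 |
| Tuesday's | 80.0 | 84.9 | 13.6 |
| Tuesday's | 120 | 75.3 | 19.3 |

(readings scatter by 1 percentage point)

- at the start none of the solid electrophile is in solution
- what has only dissolved of solid electrophile counts as not reacted

- part of the solid electrophile that has reacted (what has only dissolved counts as not reacted) at the end, beta
- part of the solid electrophile that has reacted (what has only dissolved counts as not reacted) at the end, delta
- part of the solid electrophile that has reacted (what has only dissolved counts as not reacted) at the end, zeta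
- what raising the concentration of nucleophile from its lowest to its highest value here does to the part of the solid electrophile that has reacted (what has only dissolved counts as not reacted) (changes below 5 percentage points count as none) (it rises / no change / it falls)

- At its last reading Wednesday's run gives 0.809 and Tuesday's 0.781 for the capture ratio r, product made so far per solid electrophile lost so far: a ratio of amounts at one moment, which can drift as a run goes on.
- The solid loses 0.00162 M min⁻¹ in Wednesday's run and 0.00165 M min⁻¹ in Tuesday's, though the charges differ. If that pace holds for 3.0 h, a charge of 0.40 M loses a share L = 73.1%.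
- Now I turn the question round. For "no change", the most that better capture can add, L(1 − r), must stay under 5 percentage points, so r at 0.400 M of nucleophile must already exceed 0.932.
- Both runs were made at that nucleophile charge, and at their last readings both stand below this line. Wednesday's stands 0.123 short, while the scatter of a reading moves r by about 0.0308.
- So I commit to a rise. Carrying r unchanged from the last reading to 3.0 h is my own assumption; with it zeta stands near 59.1%, beta near L, delta between.
- The forecast gives beta 70%, delta 67% and zeta 59%, with the trend "it rises", on the ground that “More nucleophile shrinks the pool, so conversion approaches the cap”.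
- The flasks give beta 77.3%, delta 70.5% and zeta 48.6%: it rises, by 29 points.

    nucleophile + acid set free ⇌ protonated nucleophile, settled at all times (K = 1500 L mol⁻¹)
    solid electrophile ⇌ electrophile, rate k2*(cs2 - [electrophile]) while solid is left; crystals form when [electrophile] > cs2 (solubility = 0.230 M, k = 1.30 × 10⁻⁴ s⁻¹)
    electrophile + nucleophile → acid set free + product (k = 0.00440 L mol⁻¹ s⁻¹)

- At its end zeta has r = 0.709, lower than Wednesday's reading, and beta has 0.979, past the line. The main reason is the difference in concentration of nucleophile: with that difference taken away, beta's 77.3% falls to 48.6%. A neighbour of zeta charged with 0.10 M of nucleophile shows the same thing further on: nucleophile is its limiting reagent, with 1.9% still free at the end, r is 0.274, and electrophile stands at 37.5%.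

The data stem from a simulated flask for an exercise, noise included.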